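**Overview**

- Cuts, in retrosynthetic order: the C8–O aryl ester and the C3–C4 epoxide; the C4 methyl (back to a C4 ketone) and the C10 carbinol (back to a C9–C10 epoxide); the C7–C8 bond by a retro-[3,3] shift; the C6=C7 alkene (Wittig); the C1–C5 and C5–C10 bonds (carbene addition); the C2–C3 bond (dianion alkylation).
- Enabling feature: in the seven-membered ring (C1, C5, C6, C7, C8, C9, C10) the adjacent carbons C7 (isopropyl) and C8 (oxygen), trans to each other, face the fusion carbon C1. A bond drawn from C5 to C10 therefore converts the ring into a cyclopropane (C1, C5, C10) on the cyclopentane carrying two cis alkenyl arms, C5–C6=C7 and C10–C9=C8.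
- Forward: a linear dienylboronate β-keto ester is built; one copper-carbene step closes cyclopentanone and cyclopropane together; the Cope rearrangement expands the cyclopropane to the cycloheptadiene; the C9–C10 epoxide is made and opened by hydride; the C3–C4 epoxide is closed last.
- Stereochemistry: the chiral copper catalyst fixes C1. The boat Cope relays it to C7 and C8, and C–B oxidation retains. C10 comes from epoxidation anti to the C8 silyl ether followed by hydride opening at C9, C5 from hydroxyl-directed hydrogenation, and C3/C4 from epoxidation directed by the C10 hydroxyl.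

Key step: step 9

Remark on numbering: guaiane numbering is used for all carbons; α is the face of H-1, β the opposite face (the face of H-5 and of the C8 oxygen in the target).
Assumption: the (S,S)-tert-butyl bis(oxazoline) complex of CuOTf is taken to give the (1R,5S,6S) cyclopropane drawn; if the sense of induction proves opposite, the (R,R) ligand is used and nothing else changes.

**Route**

Step 1
Reactants: 1 (E)-3-methylpent-2-en-4-yn-1-ol
Product: 3 (2E,4E)-3-methyl-5-(4,4,5,5-tetramethyl-1,3,2-dioxaborolan-2-yl)penta-2,4-dien-1-ol, via O-borylated dienylboronate 2 (not isolated)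
Conditions: HBpin (2.3 equiv), Cp2Zr(H)Cl (10 mol %), Et3N (10 mol %), CH2Cl2, 0 °C → rt; then H2O, 0 °C
Reagents that add atoms: pinacolborane, CC1(C)OBOC1(C)C
Why: Zirconocene-hydride-catalysed alkyne hydroboration, in which syn hydrozirconation of the terminal alkyne and Zr-to-B exchange should give the E-alkenylboronate with boron on the terminal carbon (C8), while the hydroxyl is held in the flask as its pinacol borate (one extra equivalent of HBpin, loss of H2) and released by water.

Step 2
Reactants: 3 (2E,4E)-3-methyl-5-(pinacolboryl)penta-2,4-dien-1-ol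
Product: 4 2-[(1E,3E)-5-bromo-3-methylpenta-1,3-dien-1-yl]-4,4,5,5-tetramethyl-1,3,2-dioxaborolane
Conditions: CBr4, PPh3, CH2Cl2, −20 → 0 °C; used without storage
Reagents that add atoms: carbon tetrabromide, BrC(Br)(Br)Br
Why: Appel reaction, where bromide displaces the oxyphosphonium group at the primary allylic carbon by SN2, so both alkene geometries and the alkenylboronate should be unaffected.

Step 3
Reactants: 5 methyl acetoacetate; 4 dienyl bromide boronate
Product: 7 methyl (6E,8E)-7-methyl-3-oxo-9-(pinacolboryl)nona-6,8-dienoate, via acetoacetate dianion 6 (not isolated)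
Conditions: 5 (1.5 equiv), NaH, THF, 0 °C; n-BuLi, 0 °C; then 4, −78 → 0 °C; 1 M HCl, 0 °C
Reagents that add atoms: none
Why: Acetoacetate dianion γ-alkylation, in which the more reactive terminal carbanion attacks the primary allylic bromide by SN2 to form C2–C3, and the pinacol boronate is at most reversibly complexed at low temperature.

Step 4
Reactants: 7 dienyl β-keto ester
Product: 8 methyl (6E,8E)-2-diazo-7-methyl-3-oxo-9-(pinacolboryl)nona-6,8-dienoate
Conditions: 4-acetamidobenzenesulfonyl azide, Et3N, MeCN, 0 °C → rt
Reagents that add atoms: 4-acetamidobenzenesulfonyl azide, CC(=O)Nc1ccc(cc1)S(=O)(=O)N=[N+]=[N-]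
Why: Regitz diazo transfer to the doubly activated methylene (C5), a mild base-mediated process to which boronate and diene are inert.

Step 5
Reactants: 8 diazo β-keto ester
Product: 9 methyl (1R,5S,6S)-6-methyl-2-oxo-6-[(E)-2-(pinacolboryl)ethenyl]bicyclo[3.1.0]hexane-1-carboxylate (6-methyl endo; 6-alkenyl exo and cis to the ester)
Conditions: (CuOTf)2·C6H6 (2.5 mol %, monovalent copper), 2,2'-isopropylidenebis[(4S)-4-tert-butyl-2-oxazoline] (6 mol %), toluene, 50 °C, slow addition of 8
Reagents that add atoms: none
Why: Copper-carbene intramolecular cyclopropanation, in which carbene carbon C5 adds across the proximal trisubstituted C1=C10 bond (the only addition that closes a five-membered ring, and the more electron-rich alkene), closing cyclopentanone and cyclopropane at once; the addition is stereospecific (E alkene gives endo methyl and exo borylvinyl) and the C2-symmetric ligand selects the alkene face, setting C1, C5 and C10 as one enantiomer.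

Step 6
Reactants: 9 bicyclic keto ester
Product: 10 1-(hydroxymethyl)-6-methyl-6-[(E)-2-(pinacolboryl)ethenyl]bicyclo[3.1.0]hexan-2-ol (cyclopropane configuration as in 9; carbinol at guaiane C4 as an epimer mixture)
Conditions: i-Bu2AlH (4.5 equiv), CH2Cl2, −78 → −20 °C; aq. KNaC4H4O6 (potassium sodium tartrate)
Reagents that add atoms: none
Why: Aluminium hydride reduction of the ester to the primary carbinol and of the ketone to the C4 carbinol (its configuration is irrelevant because it is re-oxidised), with pinacol boronate, alkene and cyclopropane expected to be inert at low temperature.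

Step 7
Reactants: 10 cyclopropyl diol
Product: 11 6-methyl-2-oxo-6-[(E)-2-(pinacolboryl)ethenyl]bicyclo[3.1.0]hexane-1-carbaldehyde (configuration as in 9)
Conditions: Dess–Martin periodinane (3 equiv), pyridine, CH2Cl2, 0 °C → rt
Reagents that add atoms: none
Why: Dess–Martin oxidation of both carbinols under buffered, non-acidic conditions that should spare the doubly activated vinylcyclopropane and the boronate; C5 is quaternary, so the formyl ketone cannot enolise.

Step 8
Reactants: 11 bridgehead keto aldehyde; 12 isobutyltriphenylphosphonium bromide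
Product: 14 6-methyl-1-[(Z)-3-methylbut-1-en-1-yl]-6-[(E)-2-(pinacolboryl)ethenyl]bicyclo[3.1.0]hexan-2-one (configuration as in 9; the two alkenyl groups cis on the cyclopropane), via isobutylidene ylide 13 (not isolated)
Conditions: 12, NaN(SiMe3)2, THF, 0 °C; then 11, −78 → −20 °C; work-up below 10 °C, used at once
Reagents that add atoms: none
Why: Wittig olefination with a non-stabilised ylide under lithium-free conditions, which proceeds through the kinetically formed cis-oxaphosphetane to the Z alkene; the ylide should take the aldehyde rather than the ketone, which is shielded by the adjacent quaternary cyclopropane carbon.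

Step 9
Reactants: 14 cis-dialkenylcyclopropane
Product: 15 7α-isopropyl-10-methyl-8β-(pinacolboryl)-15-norguaia-5,9-dien-4-one (1αH, 7βH, 8αH)
Conditions: toluene (0.02 M, degassed), 2,6-di-tert-butyl-4-methylphenol (cat.), 90 °C
Reagents that add atoms: none
Why: A concerted, suprafacial [3,3] sigmatropic shift of the cis-1,2-dialkenylcyclopropane (divinylcyclopropane–cycloheptadiene Cope rearrangement, best matched by the known expansions of 1,6-dialkenylbicyclo[3.1.0]hexanes to hydroazulenes): the termini C7 and C8 bond while the strained C5–C10 bond breaks and the π bonds move to C5=C6 and C9=C10. The seven-membered ring (C1, C5, C6, C7, C8, C9, C10) therefore arises by pericyclic ring expansion of the three-membered ring onto the existing cyclopentanone, a closure outside the endo/exo classification, driven by strain release and by conjugation of the new C5=C6 bond with the C4 ketone. C7 and C8 are set by the boat transition state in which both arms fold over the cyclopropane: the inward Z-isopropyl ends on the face of H-1 and the outward E-boron on the opposite face, giving 7α-isopropyl, 8β-boron and a trans C7/C8 pair, while C1 is carried through from step 5. The step needs this boat to be the only path followed, and the bicyclic frame secures it by holding the bridgehead (C5) and exo (C10) arms cis with no access to a trans isomer, so that the fixed Z and E geometries translate directly into configuration. The inward isopropyl meets only H-1, which should cost heating but not block the reaction, and the endo C10 methyl is trans to the C5 arm, so no homodienyl 1,5-hydrogen shift can compete.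

Step 10
Reactants: 15 allylic boronate
Product: 16 8β-hydroxy-15-norguaia-5,9-dien-4-one (1αH, 7βH)
Conditions: NaBO3·4H2O, THF/H2O (1:1), 0 °C → rt
Reagents that add atoms: sodium perborate, O[B-]1(O)OO[B-](O)(O)OO1.[Na+].[Na+]
Why: Oxidation of the C–B bond by 1,2-shift of C8 from boron to oxygen with retention, so the 8β-boronate should become the 8β-alcohol without allylic transposition, perborate being mild enough to leave the hindered enone alone.

Step 11
Reactants: 16 dienone alcohol
Product: 17 8β-(tert-butyldimethylsilyloxy)-15-norguaia-5,9-dien-4-one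
Conditions: TBSCl, imidazole, DMAP (cat.), DMF, rt
Reagents that add atoms: tert-butyldimethylsilyl chloride, CC(C)(C)[Si](C)(C)Cl
Why: Standard silylation of the secondary alcohol, which removes the hydroxyl as a syn-directing group and places a bulky substituent on the β face next to C9=C10.

Step 12
Reactants: 17 silyl ether
Product: 18 9α,10α-epoxy-8β-(tert-butyldimethylsilyloxy)-15-norguai-5-en-4-one
Conditions: mCPBA, CH2Cl2, 0 °C
Reagents that add atoms: 3-chloroperbenzoic acid, OOC(=O)c1cccc(Cl)c1
Why: Prilezhaev epoxidation of the electron-rich trisubstituted C9=C10 bond (the enone alkene is too electron-poor to react); the 8β silyl ether and the β-disposed C1–C2 bond screen the β face, so oxygen should arrive on the α face, the side of H-1 and H-8, which fixes the C10–O bond.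

Step 13
Reactants: 18 epoxy silyl ether
Product: 19 9α,10α-epoxy-8β-hydroxy-15-norguai-5-en-4-one
Conditions: n-Bu4NF, AcOH (1:1), THF, 0 °C → rt
Reagents that add atoms: none
Why: Fluoride desilylation, buffered with acetic acid so that no free alkoxide is present to trigger Payne rearrangement of the epoxy alcohol or γ-deprotonation of the enone.

Step 14
Reactants: 19 epoxy enone alcohol
Product: 20 9α,10α-epoxy-8β-hydroxy-15-norguaian-4-one (trans-fused; 1αH, 5βH, 7βH)
Conditions: [Ir(cod)(PCy3)(py)]PF6 (5 mol %), H2 (1 atm), CH2Cl2, rt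
Reagents that add atoms: none
Why: Hydroxyl-directed hydrogenation with the cationic monovalent iridium catalyst, in which the homoallylic 8β-hydroxyl binds the metal and both hydrogens are delivered to the β face of C5=C6, setting H-5 β and hence the trans ring fusion.

Step 15
Reactants: 20 epoxy ketone alcohol
Product: 21 9α,10α-epoxy-8β-(triethylsilyloxy)-15-norguaian-4-one
Conditions: TESCl, imidazole, CH2Cl2, 0 °C → rt
Reagents that add atoms: triethylsilyl chloride, CC[Si](Cl)(CC)CC
Why: Silylation masks the C8 hydroxyl so that the strong base of the next step cannot form an epoxy alkoxide (Payne rearrangement) or consume the triflating agent.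

Step 16
Reactants: 21 silyl-protected epoxy ketone
Product: 23 9α,10α-epoxy-8β-(triethylsilyloxy)-15-norguai-3-en-4-yl trifluoromethanesulfonate, via lithium C3 enolate 22 (not isolated)
Conditions: LiN(SiMe3)2, THF, −78 °C; then PhNTf2, −78 → 0 °C
Reagents that add atoms: N-phenylbis(trifluoromethanesulfonimide), O=S(=O)(N(c1ccccc1)S(=O)(=O)C(F)(F)F)C(F)(F)F
Why: Kinetic deprotonation at the C3 methylene rather than the C5 ring-fusion methine, then O-sulfonylation of the enolate, places the alkene at C3=C4 and leaves the C5 configuration untouched.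

Step 17
Reactants: 23 enol triflate
Product: 24 9α,10α-epoxy-8β-(triethylsilyloxy)guai-3-ene
Conditions: MeZnCl (2 equiv), Pd(PPh3)4 (5 mol %, zerovalent palladium), THF, 50 °C
Reagents that add atoms: methylzinc chloride, C[Zn]Cl
Why: Negishi coupling of the alkenyl triflate installs the C4 methyl (C15) under base-free conditions that the epoxide and silyl ether should tolerate; a methyl group has no β-hydrogen to eliminate.

Step 18
Reactants: 24 methylated silyl ether
Product: 25 9α,10α-epoxyguai-3-en-8β-ol
Conditions: n-Bu4NF, AcOH (1:1), THF, 0 °C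
Reagents that add atoms: none
Why: Buffered fluoride cleavage of the triethylsilyl ether frees the C8 hydroxyl needed to steer the hydride in the next step.

Step 19
Reactants: 25 epoxy alcohol
Product: 26 guai-3-ene-8β,10α-diol (1αH, 5βH, 7βH)
Conditions: NaAlH2(OCH2CH2OMe)2, THF, 0 °C → rt; aq. KNaC4H4O6 (potassium sodium tartrate)
Reagents that add atoms: none
Why: Hydride opening of a 2,3-epoxy alcohol, in which the aluminium-bound C8 alkoxide passes hydride to the adjacent C9 from the β face, anti to the α C9–O bond; C9 is also the less substituted epoxide carbon, so the C10–O bond stays and the 10α tertiary alcohol (1,3-diol) results.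

Step 20
Reactants: 26 diol; 27 4-acetoxybenzoic acid
Product: 28 10α-hydroxyguai-3-en-8β-yl 4-acetoxybenzoate
Conditions: DCC, DMAP, CH2Cl2, 0 °C → rt
Reagents that add atoms: none
Why: Steglich esterification acylates only the secondary C8 hydroxyl because the tertiary C10 hydroxyl is too hindered, and the phenol is carried as its acetate to prevent self-acylation.

Step 21
Reactants: 28 alkene ester
Product: 29 3α,4α-epoxy-10α-hydroxyguaian-8β-yl 4-acetoxybenzoate
Conditions: VO(acac)2 (5 mol %), t-BuOOH (1.5 equiv, decane), CH2Cl2, 0 °C → rt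
Reagents that add atoms: tert-butyl hydroperoxide, CC(C)(C)OO
Why: Vanadium-catalysed hydroxyl-directed epoxidation, here with a tertiary bishomoallylic alcohol as in known terpene-alcohol cases: the 10α-hydroxyl binds the vanadium alkyl peroxide and should deliver oxygen to the α face of C3=C4 (reached through C10–C1–C2–C3), setting C3 and C4; the α-hydroxyl cannot open the α-epoxide because backside attack is geometrically excluded.

Step 22
Reactants: 29 epoxy aryl acetate
Product: 30 (1R,3R,4S,5S,7S,8R,10R)-3α,4α-epoxy-10α-hydroxyguaian-8β-yl 4-hydroxybenzoate (CNP0225095.2)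
Conditions: K2CO3, MeOH, 0 °C
Reagents that add atoms: none
Why: Chemoselective methanolysis of the aryl acetate, which transesterifies far faster than the hindered secondary benzoate (further deactivated once the para-phenoxide forms), with epoxide and tertiary alcohol inert to mild carbonate.

**Compound list**

1 | (E)-3-methylpent-2-en-4-yn-1-ol | OC/C=C(C)/C#C | starting material
2 | 2-{[(2E,4E)-3-methyl-5-(pinacolboryl)penta-2,4-dien-1-yl]oxy}-4,4,5,5-tetramethyl-1,3,2-dioxaborolane | CC1(C)OB(OC/C=C(C)/C=C/B2OC(C)(C)C(C)(C)O2)OC1(C)C | intermediate (not isolated)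
3 | (2E,4E)-3-methyl-5-(4,4,5,5-tetramethyl-1,3,2-dioxaborolan-2-yl)penta-2,4-dien-1-ol | OC/C=C(C)/C=C/B1OC(C)(C)C(C)(C)O1 | intermediate
4 | 2-[(1E,3E)-5-bromo-3-methylpenta-1,3-dien-1-yl]-4,4,5,5-tetramethyl-1,3,2-dioxaborolane | BrC/C=C(C)/C=C/B1OC(C)(C)C(C)(C)O1 | intermediate
5 | methyl acetoacetate | COC(=O)CC(C)=O | starting material
6 | sodium lithium dianion of methyl acetoacetate | COC(=O)[CH-]C(=O)[CH2-].[Na+].[Li+] | intermediate (not isolated)
7 | methyl (6E,8E)-7-methyl-3-oxo-9-(pinacolboryl)nona-6,8-dienoate | COC(=O)CC(=O)CC/C=C(C)/C=C/B1OC(C)(C)C(C)(C)O1 | intermediate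
8 | methyl (6E,8E)-2-diazo-7-methyl-3-oxo-9-(pinacolboryl)nona-6,8-dienoate | COC(=O)C(=[N+]=[N-])C(=O)CC/C=C(C)/C=C/B1OC(C)(C)C(C)(C)O1 | intermediate
9 | methyl (1R,5S,6S)-6-methyl-2-oxo-6-[(E)-2-(pinacolboryl)ethenyl]bicyclo[3.1.0]hexane-1-carboxylate | COC(=O)[C@]12C(=O)CC[C@H]1[C@]2(C)/C=C/B3OC(C)(C)C(C)(C)O3 | intermediate
10 | 1-(hydroxymethyl)-6-methyl-6-[(E)-2-(pinacolboryl)ethenyl]bicyclo[3.1.0]hexan-2-ol (cyclopropane as in 9, carbinol epimers) | OC[C@]12C(O)CC[C@H]1[C@]2(C)/C=C/B3OC(C)(C)C(C)(C)O3 | intermediate
11 | 6-methyl-2-oxo-6-[(E)-2-(pinacolboryl)ethenyl]bicyclo[3.1.0]hexane-1-carbaldehyde (configuration as in 9) | O=C[C@]12C(=O)CC[C@H]1[C@]2(C)/C=C/B3OC(C)(C)C(C)(C)O3 | intermediate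
12 | isobutyltriphenylphosphonium bromide | CC(C)C[P+](c1ccccc1)(c1ccccc1)c1ccccc1.[Br-] | starting material
13 | (2-methylpropylidene)triphenylphosphorane | CC(C)C=P(c1ccccc1)(c1ccccc1)c1ccccc1 | intermediate (not isolated)
14 | 6-methyl-1-[(Z)-3-methylbut-1-en-1-yl]-6-[(E)-2-(pinacolboryl)ethenyl]bicyclo[3.1.0]hexan-2-one (configuration as in 9) | CC(C)/C=C\[C@]12C(=O)CC[C@H]1[C@]2(C)/C=C/B3OC(C)(C)C(C)(C)O3 | intermediate
15 | 7α-isopropyl-10-methyl-8β-(pinacolboryl)-15-norguaia-5,9-dien-4-one (1αH) | CC(C)[C@@H]1C=C2[C@@H](CCC2=O)C(C)=C[C@H]1B3OC(C)(C)C(C)(C)O3 | intermediate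
16 | 8β-hydroxy-15-norguaia-5,9-dien-4-one (1αH, 7βH) | CC(C)[C@@H]1C=C2[C@@H](CCC2=O)C(C)=C[C@H]1O | intermediate
17 | 8β-(tert-butyldimethylsilyloxy)-15-norguaia-5,9-dien-4-one | CC(C)[C@@H]1C=C2[C@@H](CCC2=O)C(C)=C[C@H]1O[Si](C)(C)C(C)(C)C | intermediate
18 | 9α,10α-epoxy-8β-(tert-butyldimethylsilyloxy)-15-norguai-5-en-4-one | CC(C)[C@@H]1C=C2[C@@H](CCC2=O)[C@]3(C)O[C@@H]3[C@H]1O[Si](C)(C)C(C)(C)C | intermediate
19 | 9α,10α-epoxy-8β-hydroxy-15-norguai-5-en-4-one | CC(C)[C@@H]1C=C2[C@@H](CCC2=O)[C@]3(C)O[C@@H]3[C@H]1O | intermediate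
20 | 9α,10α-epoxy-8β-hydroxy-15-norguaian-4-one (1αH, 5βH, 7βH) | CC(C)[C@@H]1C[C@H]2[C@@H](CCC2=O)[C@]3(C)O[C@@H]3[C@H]1O | intermediate
21 | 9α,10α-epoxy-8β-(triethylsilyloxy)-15-norguaian-4-one | CC(C)[C@@H]1C[C@H]2[C@@H](CCC2=O)[C@]3(C)O[C@@H]3[C@H]1O[Si](CC)(CC)CC | intermediate
22 | lithium C3=C4 enolate of 21 | CC(C)[C@@H]1C[C@H]2[C@@H](CC=C2[O-])[C@]3(C)O[C@@H]3[C@H]1O[Si](CC)(CC)CC.[Li+] | intermediate (not isolated)
23 | 9α,10α-epoxy-8β-(triethylsilyloxy)-15-norguai-3-en-4-yl trifluoromethanesulfonate | CC(C)[C@@H]1C[C@H]2[C@@H](CC=C2OS(=O)(=O)C(F)(F)F)[C@]3(C)O[C@@H]3[C@H]1O[Si](CC)(CC)CC | intermediate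
24 | 9α,10α-epoxy-8β-(triethylsilyloxy)guai-3-ene | CC(C)[C@@H]1C[C@H]2[C@@H](CC=C2C)[C@]3(C)O[C@@H]3[C@H]1O[Si](CC)(CC)CC | intermediate
25 | 9α,10α-epoxyguai-3-en-8β-ol | CC(C)[C@@H]1C[C@H]2[C@@H](CC=C2C)[C@]3(C)O[C@@H]3[C@H]1O | intermediate
26 | guai-3-ene-8β,10α-diol (1αH, 5βH, 7βH) | CC(C)[C@@H]1C[C@H]2[C@@H](CC=C2C)[C@](C)(O)C[C@H]1O | intermediate
27 | 4-acetoxybenzoic acid | CC(=O)Oc1ccc(cc1)C(O)=O | starting material
28 | 10α-hydroxyguai-3-en-8β-yl 4-acetoxybenzoate | CC(C)[C@@H]1C[C@H]2[C@@H](CC=C2C)[C@](C)(O)C[C@H]1OC(=O)c1ccc(OC(C)=O)cc1 | intermediate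
29 | 3α,4α-epoxy-10α-hydroxyguaian-8β-yl 4-acetoxybenzoate | CC(C)[C@@H]1C[C@H]2[C@@H](C[C@H]3O[C@]32C)[C@](C)(O)C[C@H]1OC(=O)c1ccc(OC(C)=O)cc1 | intermediate
30 | (1R,3R,4S,5S,7S,8R,10R)-3α,4α-epoxy-10α-hydroxyguaian-8β-yl 4-hydroxybenzoate (1αH, 5βH, 7βH) | CC(C)[C@@H]1C[C@H]2[C@@H](C[C@H]3O[C@]32C)[C@](C)(O)C[C@H]1OC(=O)c1ccc(O)cc1 | target

**Step count**

Total: 22 steps. Longest linear sequence: 22 steps (1 → 30); compounds 5, 12 and 27 enter as bought materials.

**Steps most likely to fail, with fallbacks**

Step 5. The process at risk is weak enantiofacial discrimination by the copper carbene of a methyl diazo β-keto ester, a class that responds less well to bis(oxazoline) ligands than sulfone or bulky-ester analogues; every later compound would inherit the shortfall. The fallback replaces catalyst control by a covalent auxiliary with separation of diastereomers. Setting out from bromide 4, the dianion of bought (−)-menthyl acetoacetate (NaH, then n-BuLi, THF) would be alkylated to the menthyl dienyl β-keto ester F1. Diazo transfer (4-acetamidobenzenesulfonyl azide, Et3N) would give the menthyl diazo ester F2. Cyclopropanation with Rh2(OAc)4 (CH2Cl2, rt) would give two diastereomeric bicyclic esters, from which the menthyl (1R,5S,6S)-bicyclic keto ester F3 is taken by chromatography or crystallisation. Reduction with i-Bu2AlH then cleaves the auxiliary and comes back to the route at diol 10.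

Step 8. The process at risk is the ylide acting on the wrong carbonyl or as a base: addition to or enolisation of the C4 ketone, or nucleophilic loss of the formyl group from the non-enolisable β-keto aldehyde, before the Z alkene has formed. The fallback keeps the two oxidation levels apart. Setting out from diol 10, TEMPO with PhI(OAc)2 (CH2Cl2, rt) would oxidise only the primary carbinol to the cyclopropyl hydroxy aldehyde F4. Wittig reaction with ylide 13 (2.2 equiv, −78 → 0 °C) would give the (Z)-alkenyl cyclopropyl carbinol F5. Dess–Martin oxidation at 0 °C would then form the ketone and come back to the route at 14.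

Step 21. The process at risk is poor facial selectivity: a tertiary bishomoallylic hydroxyl directs only weakly, and the alkene is likely to have an inherent bias for attack on the β face (anti to the allylic C5–C6 bond), which would give the 3β,4β-epoxide or mixtures. The fallback uses that bias and inverts it through a halohydrin. Setting out from 28, NBS in aqueous THF (0 °C) would form the bromonium ion on the β face, and water would open it at the tertiary C4 from the α face to give the 3β-bromo-4α,10α-dihydroxyguaian-8β-yl 4-acetoxybenzoate F6. The 10α-hydroxyl cannot intercept this bromonium ion, because a bridge from C10 could reach C3 or C4 only on the β face. K2CO3 in MeOH would then close the α-epoxide by backside displacement of bromide at C3 and cleave the aryl acetate in the same operation, coming back to the route at target 30. This fallback helps only if the bias is indeed for the β face; an unselective alkene would give mixtures by either method.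

**Further compounds**

F1 | step 5 | (1R,2S,5R)-2-isopropyl-5-methylcyclohexyl (6E,8E)-7-methyl-3-oxo-9-(pinacolboryl)nona-6,8-dienoate | CC(C)[C@@H]1CC[C@@H](C)C[C@H]1OC(=O)CC(=O)CC/C=C(C)/C=C/B2OC(C)(C)C(C)(C)O2
F2 | step 5 | (1R,2S,5R)-2-isopropyl-5-methylcyclohexyl (6E,8E)-2-diazo-7-methyl-3-oxo-9-(pinacolboryl)nona-6,8-dienoate | CC(C)[C@@H]1CC[C@@H](C)C[C@H]1OC(=O)C(=[N+]=[N-])C(=O)CC/C=C(C)/C=C/B2OC(C)(C)C(C)(C)O2
F3 | step 5 | (1R,2S,5R)-2-isopropyl-5-methylcyclohexyl (1R,5S,6S)-6-methyl-2-oxo-6-[(E)-2-(pinacolboryl)ethenyl]bicyclo[3.1.0]hexane-1-carboxylate | CC(C)[C@@H]1CC[C@@H](C)C[C@H]1OC(=O)[C@]23C(=O)CC[C@H]2[C@]3(C)/C=C/B4OC(C)(C)C(C)(C)O4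
F4 | step 8 | 2-hydroxy-6-methyl-6-[(E)-2-(pinacolboryl)ethenyl]bicyclo[3.1.0]hexane-1-carbaldehyde (cyclopropane as in 9, carbinol epimers) | O=C[C@]12C(O)CC[C@H]1[C@]2(C)/C=C/B3OC(C)(C)C(C)(C)O3
F5 | step 8 | 6-methyl-1-[(Z)-3-methylbut-1-en-1-yl]-6-[(E)-2-(pinacolboryl)ethenyl]bicyclo[3.1.0]hexan-2-ol (cyclopropane as in 9, carbinol epimers) | CC(C)/C=C\[C@]12C(O)CC[C@H]1[C@]2(C)/C=C/B3OC(C)(C)C(C)(C)O3
F6 | step 21 | 3β-bromo-4α,10α-dihydroxyguaian-8β-yl 4-acetoxybenzoate | CC(C)[C@@H]1C[C@H]2[C@@H](C[C@H](Br)[C@@]2(C)O)[C@](C)(O)C[C@H]1OC(=O)c1ccc(OC(C)=O)cc1
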